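**Retrosynthetic overview**
1. 12 ⇒ 9: one oxidative radical cascade on a monocyclic, dearomatised acylphloroglucinol closes three rings: the cyclopentane (C3–CH bond), the seven-membered ring (CH2–C7 bond), then ring B (C8–C1 bond).
2. 9 ⇒ 7: a catalytic enantioselective dearomative C-prenylation creates the C5 quaternary centre, the only stereocentre carried into the cascade.
3. 7 ⇒ 3 + 5 (reductive C-alkylation); 3 ⇒ 1 + 2 (C-geranylation); 5 ⇐ ester 4.
4. Ring order: ring A is bought as the phloroglucinol core; ring D (cyclopentane), ring C (seven-membered) and ring B are all formed in the last step, in that order.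

Locants used below: C1 = benzoyl-bearing ring carbon; C2, C4, C9 = carbonyl carbons; C3 = ring carbon bearing the pentenyl chain; C5 = quaternary geranyl carbon; C6–C7–C8 = the CH2–CH–C(CH3)2 unit that comes from the prenyl group. Geranyl = (2E)-3,7-dimethylocta-2,6-dien-1-yl; prenyl = 3-methylbut-2-en-1-yl.

Assumption: the (R,R)-Trost ligand is written as the one that gives (R)-9; if a first run shows the opposite sense, the mirror-image ligand is used under the same conditions.
Assumption: enolised triketones are drawn as one tautomer; 2,4,6-trihydroxybenzophenone is taken as a purchasable starting material.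

**Step 1**
Reactants: 1 2,4,6-trihydroxybenzophenone; 2 geranyl bromide
Product: 3 3-geranyl-2,4,6-trihydroxybenzophenone
Conditions: DBU (1.0 equiv), THF, 0 °C to rt
Reagents that add atoms: none
Why: C-alkylation of the acylphloroglucinol phenolate with an allylic bromide at a ring carbon flanked by two oxygens; 1 is symmetric, so there is one mono-C-alkylation product, and one equivalent of bromide limits over-alkylation.

**Step 2**
Reactants: 4 methyl 3,3-dimethylpent-4-enoate
Product: 5 3,3-dimethylpent-4-enal
Conditions: i-Bu2AlH (1.05 equiv), CH2Cl2, −78 °C; aqueous potassium sodium tartrate work-up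
Reagents that add atoms: none
Why: Partial reduction of an ester with i-Bu2AlH; the aluminium hemiacetal is stable at −78 °C and releases the aldehyde only on work-up.

**Step 3**
Reactants: 3 3-geranyl-2,4,6-trihydroxybenzophenone; 5 3,3-dimethylpent-4-enal
Product: 7 3-geranyl-5-(3,3-dimethylpent-4-en-1-yl)-2,4,6-trihydroxybenzophenone, via ortho-quinone methide 6 (not isolated)
Conditions: L-proline (20 mol %), Hantzsch ester (1.1 equiv), EtOH, rt
Reagents that add atoms: none
Why: Three-component reductive alkylation (Knoevenagel condensation, then transfer hydrogenation): the single free ring CH condenses with the aldehyde to the alkylidene 6, which takes hydride from the Hantzsch ester and re-aromatises; the neutral conditions spare the geranyl group.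

**Step 4**
Reactants: 7 3-geranyl-5-(3,3-dimethylpent-4-en-1-yl)-2,4,6-trihydroxybenzophenone; 8 prenyl acetate
Product: 9 (6R)-4-benzoyl-2-(3,3-dimethylpent-4-en-1-yl)-6-geranyl-3,5-dihydroxy-6-prenylcyclohexa-2,4-dien-1-one
Conditions: Pd2(dba)3·CHCl3 (2.5 mol %), (R,R)-DACH-phenyl Trost ligand (7.5 mol %), K2CO3 (1.1 equiv), toluene, 0 °C
Reagents that add atoms: none
Why: Proposed new method: zerovalent palladium ionises 8 to the 1,1-dimethylallyl complex, the soft phenolate carbon attacks its CH2 terminus outer-sphere inside the chiral pocket of the Trost ligand so that one enantiotopic face of the geranyl-bearing carbon is alkylated and C5 becomes R, and O-prenyl ethers re-ionise and funnel to the C-alkylated dienone; closest known reaction type is the dearomatising palladium-catalysed asymmetric allylic alkylation (Tsuji–Trost) of substituted phenols and naphthols.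

**Step 5**
Reactants: 9 (6R)-4-benzoyl-2-(3,3-dimethylpent-4-en-1-yl)-6-geranyl-3,5-dihydroxy-6-prenylcyclohexa-2,4-dien-1-one
Product: 12 target CNP0168637.1, via spiro primary radical 10 (not isolated), via tricyclic tertiary radical 11 (not isolated)
Conditions: Mn(OAc)3·2H2O (2.5 equiv), degassed AcOH, 0.005 M, rt to 40 °C, no copper salt
Reagents that add atoms: none
Why: Proposed new method: Mn(OAc)3 oxidises the enolised triketone to the C3 radical, which closes 5-exo-trig onto the chain vinyl group (10); the primary radical adds 7-exo-trig to the prenyl group held on the same face (11); 11 adds to the enol carbon C1 and a second equivalent of Mn(OAc)3 oxidises the adduct to the trione. C5 (set in step 4) decides which face carries the prenyl group and so the absolute sense of the cage; C3, C7 and C1 follow from cage geometry; the cyclopentane methine (R) comes from the 5-exo transition state that turns its hydrogen toward the crowded C4–C5 side. Closest known reaction type is the oxidative free-radical cyclisation cascade of dearomatised prenylated acylphloroglucinols with Mn(OAc)3.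

**Compound list**
1 | 2,4,6-trihydroxybenzophenone [phenyl(2,4,6-trihydroxyphenyl)methanone] | O=C(c1ccccc1)c1c(O)cc(O)cc1O | starting material
2 | geranyl bromide [(2E)-1-bromo-3,7-dimethylocta-2,6-diene] | CC(C)=CCC/C(C)=C/CBr | starting material
3 | {3-[(2E)-3,7-dimethylocta-2,6-dien-1-yl]-2,4,6-trihydroxyphenyl}(phenyl)methanone | CC(C)=CCC/C(C)=C/Cc1c(O)cc(O)c(C(=O)c2ccccc2)c1O | intermediate
4 | methyl 3,3-dimethylpent-4-enoate | COC(=O)CC(C)(C)C=C | starting material
5 | 3,3-dimethylpent-4-enal | O=CCC(C)(C)C=C | intermediate
6 | ortho-quinone methide, 2-benzoyl-4-geranyl-3,5-dihydroxy-6-(3,3-dimethylpent-4-en-1-ylidene)cyclohexa-2,4-dien-1-one (alkylidene geometry not defined) | CC(C)=CCC/C(C)=C/CC1=C(O)C(=CCC(C)(C)C=C)C(=O)C(C(=O)c2ccccc2)=C1O | intermediate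
7 | {3-(3,3-dimethylpent-4-en-1-yl)-5-[(2E)-3,7-dimethylocta-2,6-dien-1-yl]-2,4,6-trihydroxyphenyl}(phenyl)methanone | CC(C)=CCC/C(C)=C/Cc1c(O)c(CCC(C)(C)C=C)c(O)c(C(=O)c2ccccc2)c1O | intermediate
8 | prenyl acetate (3-methylbut-2-en-1-yl acetate) | CC(=O)OCC=C(C)C | starting material
9 | (6R)-4-benzoyl-2-(3,3-dimethylpent-4-en-1-yl)-6-[(2E)-3,7-dimethylocta-2,6-dien-1-yl]-3,5-dihydroxy-6-(3-methylbut-2-en-1-yl)cyclohexa-2,4-dien-1-one | CC(C)=CCC/C(C)=C/C[C@@]1(CC=C(C)C)C(=O)C(CCC(C)(C)C=C)=C(O)C(C(=O)c2ccccc2)=C1O | intermediate
10 | spiro primary radical: C3 of ring A is spiro to a 2,2-dimethylcyclopentane whose CH next to the spiro centre carries CH2•; C5 still bears geranyl and prenyl | CC(C)=CCC/C(C)=C/C[C@@]1(CC=C(C)C)C(=O)[C@@]2(CCC(C)(C)[C@H]2[CH2])C(=O)C(C(=O)c2ccccc2)=C1O | intermediate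
11 | tricyclic tertiary radical: the CH2 of 10 is bonded to C7, closing the seven-membered ring; C7 carries the C(CH3)2• group; C1 is still an enol carbon | CC(C)=CCC/C(C)=C/C[C@@]12C[C@H]([C](C)C)C[C@@H]3C(C)(C)CC[C@]3(C1=O)C(=O)C(C(=O)c1ccccc1)=C2O | intermediate
12 | CNP0168637.1: (1S,3S,5R,7R)-1-benzoyl-5-geranyl-8,8-dimethylbicyclo[3.3.1]nonane-2,4,9-trione in which C7 and C3 are joined by a CH2–CH bridge (bridge CH of R configuration) and the bridge CH and C3 are also joined by C(CH3)2–CH2–CH2, giving a cis-fused 2,2-dimethylcyclopentane | CC(C)=CCC/C(C)=C/C[C@@]12C[C@H]3C[C@@H]4C(C)(C)CC[C@]4(C1=O)C(=O)[C@@](C(=O)c1ccccc1)(C2=O)C3(C)C | target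

**Step count and risks**
Total steps: 5. Longest linear sequence: 4 steps (1 → 3 → 7 → 9 → 12); the aldehyde branch adds 1 step.

Most likely to fail, first: step 5.
- Prenyl and geranyl look the same to the C3 radical, so about half of the material should close on the geranyl face and give the constitutional isomer (homoprenyl on C8, prenyl on C5). The ceiling is therefore near 50 %, and a realistic isolated yield is 10–20 %.
- Other expected losses: direct 5-exo attack of the C3 radical on an allyl group at C5 (a bicyclo[3.2.1]octane by-product); hydrogen-atom transfer from an allylic CH2 to the primary radical; the C7 epimer of 11, which cannot reach C1; and oxidation of 11 to an isopropenyl group.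
- Fallback, setting out from 9 and coming back at 12: N-iodosuccinimide in CH2Cl2 at −20 °C iodinates C3 to give the alpha-iodo trione F1. Et3B and air in benzene at rt then start an iodine atom-transfer chain in which the same two cyclisations run without any oxidant and the tertiary radical is capped as the tertiary iodide F2. AgOTf with 2,6-di-tert-butylpyridine in CH2Cl2 at −40 °C ionises F2, and the tertiary cation alkylates the enol carbon C1 to give 12. This replaces the oxidative cascade by a radical chain plus a separate cationic ring closure; it does not remove the prenyl/geranyl partition.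

Second: step 4.
- The sense and level of asymmetric induction on this nucleophile are unknown.
- There is no intrinsic bias between the geranyl-bearing and the pentenyl-bearing ring carbon, so a regioisomeric dienone is expected and must be removed by chromatography.
- Fallback, setting out from 7 and coming back at 9: prenyl bromide with NaOMe in MeOH at 0 °C (classical C-alkylation of a dialkylated acylphloroglucinol) gives the racemic dienone F3. Preparative supercritical-fluid chromatography on a chiral stationary phase (amylose tris(3,5-dimethylphenylcarbamate)) then gives the R enantiomer, which is 9.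

Third: step 3.
- The ortho-quinone methide 6 can be trapped by a second molecule of 3 before hydride transfer, or the hindered aldehyde may condense too slowly.
- Fallback, setting out from 3 and coming back at 7: N-iodosuccinimide in MeCN at 0 °C iodinates the one free ring position to give the aryl iodide F4. Excess 3,3-dimethylpenta-1,4-diene is hydroborated once with 9-BBN in THF to give the alkylborane F5. PdCl2(dppf) and K3PO4 in DMF/H2O at 60 °C couple F5 with F4 (B-alkyl Suzuki–Miyaura) to give 7.

**Further compounds**
F1 | step 5 | (6R)-4-benzoyl-2-(3,3-dimethylpent-4-en-1-yl)-6-geranyl-5-hydroxy-2-iodo-6-prenylcyclohex-4-ene-1,3-dione (C2 epimers) | CC(C)=CCC/C(C)=C/C[C@@]1(CC=C(C)C)C(=O)C(I)(CCC(C)(C)C=C)C(=O)C(C(=O)c2ccccc2)=C1O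
F2 | step 5 | tertiary iodide corresponding to radical 11 (C7 carries a 2-iodopropan-2-yl group) | CC(C)=CCC/C(C)=C/C[C@@]12C[C@H](C(C)(C)I)C[C@@H]3C(C)(C)CC[C@]3(C1=O)C(=O)C(C(=O)c1ccccc1)=C2O
F3 | step 4 | racemic 4-benzoyl-2-(3,3-dimethylpent-4-en-1-yl)-6-geranyl-3,5-dihydroxy-6-prenylcyclohexa-2,4-dien-1-one | CC(C)=CCC/C(C)=C/CC1(CC=C(C)C)C(=O)C(CCC(C)(C)C=C)=C(O)C(C(=O)c2ccccc2)=C1O
F4 | step 3 | 3-geranyl-5-iodo-2,4,6-trihydroxybenzophenone | CC(C)=CCC/C(C)=C/Cc1c(O)c(I)c(O)c(C(=O)c2ccccc2)c1O
F5 | step 3 | 9-(3,3-dimethylpent-4-en-1-yl)-9-borabicyclo[3.3.1]nonane | C=CC(C)(C)CCB1C2CCCC1CCC2
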